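The data come from a simulation for an exercise; noise was put on by code.

- Take the ratio of over-reaction product to target, in which the amount of target made cancels: if target, once formed, is lost by a first-order step, the logarithm of one plus that ratio, the spoilage count, is simply rate times time.
- Target's share of target plus over-reaction product is then the inverse exponential of the count, so over-reaction product leads once the count passes the logarithm of two, 0.693.

the same everywhere: starting material 0.10 M
- amber: target 0.010 M; protic impurity 0.015 M; temperature 30 °C; run made earlier
- ochre: target 0.010 M; protic impurity 0.060 M; temperature 41 °C; run made earlier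
- red: target 0.015 M; protic impurity 0.030 M; temperature 30 °C; run made earlier
- Tuesday's: target 0.0100 M; protic impurity 0.0300 M; temperature 45 °C; time 3.0 h
- Wednesday's: target 0.0100 M; protic impurity 0.0300 M; temperature 25 °C; time 3.0 h

- amber (time / min: over-reaction product / %, target / %, starting material / %): 15.0: 0, 37, 62; 30.0: 1, 70, 25; 50.0: 6, 90, 5; 60.0: 5, 91, 4; 80.0: 9, 90, 0; 90.0: 9, 89, 5; 120: 19, 89, 1
- ochre (time / min: over-reaction product / %, target / %, starting material / %): 6.00: 1, 39, 58; 15.0: 4, 81, 12; 25.0: 8, 86, 6; 40.0: 18, 83, 0; 50.0: 24, 79, 0
- red (time / min: over-reaction product / %, target / %, starting material / %): 8.00: 0, 32, 77; 15.0: 1, 50, 52; 30.0: 1, 82, 19; 60.0: 7, 96, 2; 120: 18, 89, 0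

(scatter of a reading: 1.5 percentage points)

- which of these there is most of at the end, counted by the starting material in it, Tuesday's (over-reaction product / starting material / target)
- which of these there is most of at the end, counted by the starting material in it, Wednesday's (over-reaction product / starting material / target)
- the largest of these amounts at the end, in percent of the starting material charged, Tuesday's
- the largest of these amounts at the end, in percent of the starting material charged, Wednesday's

- steps thought possible: starting material + protic impurity -> quenched substrate; starting material <-> dormant form; target -> over-reaction product; starting material -> target; starting material + target -> 2 target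
- a reading of starting material is of its free form alone

- Read from late readings, with their scatter, the amber run's count climbs at 0.00184 min⁻¹ at 30 °C.
- The ochre run's count climbs at 0.00620 min⁻¹ at 41 °C, faster by a factor of 3.37.
- I charge that factor to temperature, although the ochre run also holds more protic impurity.
- Scaling the factor by degrees, you get 0.00964 min⁻¹ for Tuesday's flask and 0.00106 min⁻¹ for Wednesday's, so Wednesday's is slower by a factor of 9.09.
- Over 3.0 h, Tuesday's spoilage count, the rate times the time, comes to 1.74, above the logarithm of two. I expect over-reaction product to lead, with target's share near 17.6 %.
- Wednesday's count comes to 0.191, below it, so I expect target to lead with a share near 82.6 %. That count runs from the first minute while target is still forming, so it sits on the high side.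
- The forecast gives over-reaction product at 86 % (79 % to 92 %) for Tuesday's flask and target at 88 % (82 % to 93 %) for Wednesday's, holding that “Over-reaction is first order in target”.
- Tuesday's flask ends with over-reaction product at 88.8 %, and Wednesday's with target at 86.5 %.

    starting material + protic impurity → quenched substrate (k = 0.0710 L mol⁻¹ min⁻¹, Ea = 52.0 kJ mol⁻¹)
    starting material ⇌ dormant form (K = 0.480, k = 0.00380 min⁻¹, Ea = 100 kJ mol⁻¹, ΔH = −54.0 kJ mol⁻¹)
    target → over-reaction product (k = 9.30 × 10⁻⁴ min⁻¹, Ea = 96.0 kJ mol⁻¹)
    starting material → target (k = 1.60 × 10⁻⁵ min⁻¹, Ea = 103 kJ mol⁻¹)
    starting material + target → 2 target (k = 0.660 L mol⁻¹ min⁻¹, Ea = 71.0 kJ mol⁻¹)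
    (constants at 25 °C)

- Neither flask has come to rest. The end amounts give counts of 1.84 for Tuesday's flask and 0.132 for Wednesday's, against my 1.74 and 0.191. Wednesday's charge held at 50 °C reckons to 3.01 and gives 3.27, with over-reaction product ahead. Tuesday's target, still 16.7 % at the end, stands at 0 % after 30.0 h. Carrying Wednesday's count to 30.0 h puts target's share at 14.8 %, and the flask then holds 82.9 % over-reaction product and 20.3 % target.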